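**Plan**

- Retrosynthesis: the imide N-H is first masked as N-(2,4-dimethoxybenzyl); the indole pyrrole ring is then cut at N1-C2 and C3-C3a, giving 5-bromo-2-iodoaniline and an ethynyl group on maleimide C3.
- The alkyne-maleimide bond (Sonogashira) and the imidazole C5-maleimide C4 bond (Stille) are cut next, back to a dibromomaleimide made from dibromomaleic anhydride and the benzylamine.
- Enabling feature: indole C3 is bonded directly to maleimide C3, so an ethynyl unit on that carbon is conjugated through C3=C4 to the C5 carbonyl (a 1,6-acceptor), and its terminal carbon is the future indole C2.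
- Forward order: maleimide ring (imide formation), imidazole attached, alkyne attached and unmasked, indole pyrrole ring closed onto the purchased bromoarene, imide deprotected.
- Stereochemistry: the target has no stereocentre and no stereogenic double bond; bromine at indole C6 is fixed by the 5-bromo-2-iodo pattern of the aniline.

Key step: step 5

Remark: compounds 1, 2, 5, 7 and 10 are taken as purchasable; enamine 11 is drawn as its E isomer, but either geometry should cyclise to the same indole.

**Route**

Step 1
Reactants: 1 dibromomaleic anhydride; 2 2,4-dimethoxybenzylamine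
Product: 4 3,4-dibromo-1-(2,4-dimethoxybenzyl)pyrrole-2,5-dione, via maleamic acid 3 (not isolated)
Conditions: AcOH, 23 °C then reflux
Reagents that add atoms: none
Why: Aminolysis of the anhydride gives maleamic acid 3, which cyclodehydrates in hot acetic acid (imide formation), the acidic medium keeping the amine largely protonated so that addition-elimination at the C-Br bonds is suppressed.

Step 2
Reactants: 4 3,4-dibromo-1-(2,4-dimethoxybenzyl)pyrrole-2,5-dione; 5 1-methyl-5-(tributylstannyl)imidazole
Product: 6 3-bromo-1-(2,4-dimethoxybenzyl)-4-(1-methylimidazol-5-yl)pyrrole-2,5-dione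
Conditions: 4 (2 equiv), Pd(PPh3)4 (5 mol %), CuI (10 mol %), DMF, 50 °C
Reagents that add atoms: none
Why: Stille cross-coupling, in which the vinylogous acyl bromide undergoes oxidative addition readily, CuI speeds transmetallation of the heteroaryl stannane, and the excess of 4 together with deactivation of the remaining C-Br bond by the donor imidazole should hold the reaction at mono-substitution.

Step 3
Reactants: 6 3-bromo-1-(2,4-dimethoxybenzyl)-4-(1-methylimidazol-5-yl)pyrrole-2,5-dione; 7 trimethylsilylacetylene
Product: 8 1-(2,4-dimethoxybenzyl)-3-(1-methylimidazol-5-yl)-4-[(trimethylsilyl)ethynyl]pyrrole-2,5-dione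
Conditions: PdCl2(PPh3)2 (5 mol %), CuI (10 mol %), i-Pr2NEt, THF, 23 °C
Reagents that add atoms: none
Why: Sonogashira coupling of the activated bromide at room temperature, with a hindered tertiary amine that cannot displace bromide by addition-elimination and a silyl cap that keeps the alkyne terminus from acting as a conjugate acceptor.

Step 4
Reactants: 8 1-(2,4-dimethoxybenzyl)-3-(1-methylimidazol-5-yl)-4-[(trimethylsilyl)ethynyl]pyrrole-2,5-dione
Product: 9 1-(2,4-dimethoxybenzyl)-3-ethynyl-4-(1-methylimidazol-5-yl)pyrrole-2,5-dione
Conditions: Bu4NF (1.1 equiv), AcOH (1.5 equiv), THF, −78 → −20 °C; cold aqueous work-up, solution used at once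
Reagents that add atoms: none
Why: Fluoride-mediated protodesilylation of the alkynylsilane, buffered with acetic acid so that the acetylide is protonated as it forms and the base-sensitive ynenimide is not exposed to free fluoride or alkoxide.

Step 5
Reactants: 9 1-(2,4-dimethoxybenzyl)-3-ethynyl-4-(1-methylimidazol-5-yl)pyrrole-2,5-dione; 10 5-bromo-2-iodoaniline
Product: 13 N-(2,4-dimethoxybenzyl)didemnimide D [3-(6-bromo-1H-indol-3-yl)-1-(2,4-dimethoxybenzyl)-4-(1-methylimidazol-5-yl)pyrrole-2,5-dione], via anilinovinyl enamine 11 (not isolated), via 3H-indole tautomer 12 (not isolated)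
Conditions: 10 (1.1 equiv), DMF, 23 → 50 °C until 9 is consumed; then DABCO (3 equiv), Pd(OAc)2 (10 mol %), 90 °C
Reagents that add atoms: none
Why: Proposed new method: the ethynyl group on maleimide C3 is the far end of an ynenone (C≡C–C3=C4–C5=O), so the aniline nitrogen should add to the terminal alkyne carbon in a 1,6-aza-Michael sense (N1–C2) and protonation of the allenyl enolate at the internal carbon gives push-pull dienamine 11; the closest known reaction type is the conjugate addition of 2-haloanilines to ynones or propiolates followed by palladium-catalysed cyclisation of the N-(2-halophenyl)enaminones to 3-acylindoles, of which this is the vinylogous version. Zerovalent palladium formed from Pd(OAc)2 and the amine then inserts into the C–I bond, the nucleophilic enamine carbon attacks the divalent arylpalladium centre to give a six-membered palladacycle, and reductive elimination forms C3–C3a and gives 3H-indole 12, which tautomerises to the aromatic 1H-indole 13 while DABCO takes up HI. The pyrrole ring closes in a formally 5-endo-trig mode (both enamine carbons lie in the new ring), which the palladacycle pathway makes feasible where a direct ionic closure would not be. No stereocentre is created and the enamine geometry is immaterial, since both isomers lead to the same aromatic ring. The step needs nitrogen at the terminal carbon, which the 1,6-polarisation secures (direct attack on the tetrasubstituted maleimide C=C is hindered and reversible), and it needs reaction at iodide and not at bromide, which the much faster oxidative addition of the C–I bond under ligand-free conditions secures. Alkynylation of the aryl iodide is avoided by adding palladium only after the alkyne has been consumed.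

Step 6
Reactants: 13 N-(2,4-dimethoxybenzyl)didemnimide D
Product: 14 didemnimide D
Conditions: TFA, anisole (10 equiv), 80 °C; aqueous NaHCO3 work-up
Reagents that add atoms: none
Why: Acidolytic N-debenzylation, in which the 2,4-dimethoxybenzyl cation leaves the protonated imide and is trapped by anisole (Friedel-Crafts alkylation) before it can alkylate the indole, while the aryl bromide, the indole and the imidazolium ring are inert to the acid.

**Compound list**

1 | dibromomaleic anhydride (3,4-dibromofuran-2,5-dione) | O=C1OC(=O)C(Br)=C1Br | starting material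
2 | 2,4-dimethoxybenzylamine | COc1ccc(CN)c(OC)c1 | starting material
3 | (Z)-2,3-dibromo-4-[(2,4-dimethoxybenzyl)amino]-4-oxobut-2-enoic acid (maleamic acid, not isolated) | OC(=O)/C(Br)=C(/Br)C(=O)NCc1ccc(OC)cc1OC | intermediate
4 | 3,4-dibromo-1-(2,4-dimethoxybenzyl)pyrrole-2,5-dione | O=C1C(Br)=C(Br)C(=O)N1Cc1ccc(OC)cc1OC | intermediate
5 | 1-methyl-5-(tributylstannyl)imidazole | CCCC[Sn](CCCC)(CCCC)c1cncn1C | starting material
6 | 3-bromo-1-(2,4-dimethoxybenzyl)-4-(1-methylimidazol-5-yl)pyrrole-2,5-dione | Cn1cncc1C1=C(Br)C(=O)N(Cc2ccc(OC)cc2OC)C1=O | intermediate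
7 | trimethylsilylacetylene | C#C[Si](C)(C)C | starting material
8 | 1-(2,4-dimethoxybenzyl)-3-(1-methylimidazol-5-yl)-4-[(trimethylsilyl)ethynyl]pyrrole-2,5-dione | Cn1cncc1C1=C(C#C[Si](C)(C)C)C(=O)N(Cc2ccc(OC)cc2OC)C1=O | intermediate
9 | 1-(2,4-dimethoxybenzyl)-3-ethynyl-4-(1-methylimidazol-5-yl)pyrrole-2,5-dione | C#CC1=C(c2cncn2C)C(=O)N(Cc2ccc(OC)cc2OC)C1=O | intermediate
10 | 5-bromo-2-iodoaniline | Nc1cc(Br)ccc1I | starting material
11 | 3-[(E)-2-(5-bromo-2-iodoanilino)vinyl]-1-(2,4-dimethoxybenzyl)-4-(1-methylimidazol-5-yl)pyrrole-2,5-dione (enamine, not isolated) | Cn1cncc1C1=C(/C=C/Nc2cc(Br)ccc2I)C(=O)N(Cc2ccc(OC)cc2OC)C1=O | intermediate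
12 | 3-(6-bromo-3H-indol-3-yl)-1-(2,4-dimethoxybenzyl)-4-(1-methylimidazol-5-yl)pyrrole-2,5-dione (racemic at indole C3, transient, not isolated) | Cn1cncc1C1=C(C2C=Nc3cc(Br)ccc23)C(=O)N(Cc2ccc(OC)cc2OC)C1=O | intermediate
13 | N-(2,4-dimethoxybenzyl)didemnimide D, 3-(6-bromo-1H-indol-3-yl)-1-(2,4-dimethoxybenzyl)-4-(1-methylimidazol-5-yl)pyrrole-2,5-dione | Cn1cncc1C1=C(c2c[nH]c3cc(Br)ccc23)C(=O)N(Cc2ccc(OC)cc2OC)C1=O | intermediate
14 | didemnimide D, 3-(6-bromo-1H-indol-3-yl)-4-(1-methylimidazol-5-yl)pyrrole-2,5-dione | Cn1cncc1C1=C(c2c[nH]c3cc(Br)ccc23)C(=O)NC1=O | target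

**Step count and risks**

Total step count: 6. Longest linear sequence: 6 steps (1 or 2 to 14).

Steps most likely to fail:

1. Step 5 (proposed new method). The conjugate addition of the electron-poor, ortho-substituted aniline may be too slow, so that the terminal alkyne oligomerises or the maleimide C=C is attacked instead. The palladium stage may also stall through binding of the catalyst to imidazole N3, or lose selectivity through insertion into the C-Br bond. The fallback uses known chemistry, sets out from 6 and comes back at 13. Commercial 6-bromoindole (Brc1ccc2cc[nH]c2c1) would be deprotonated with EtMgBr in THF/toluene to 6-bromoindol-1-ylmagnesium bromide F1. This attacks bromomaleimide 6 through indole C3 by conjugate addition-elimination, the classical indolyl Grignard route to 3-aryl-4-indolylmaleimides, and should give 13 directly. Step 6 then follows unchanged.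

2. Step 4. The liberated terminal ynenimide may be destroyed by conjugate attack of fluoride, by attack of imidazole N3 of a second molecule, or by polymerisation on concentration. The fallback avoids the free alkyne, sets out from 6 and comes back at 11. Stille coupling of 6 with commercial (Z)-tributyl(2-ethoxyvinyl)stannane (Pd(PPh3)4, toluene, 90 °C) should give the stable push-pull dienol ether 1-(2,4-dimethoxybenzyl)-3-[(Z)-2-ethoxyvinyl]-4-(1-methylimidazol-5-yl)pyrrole-2,5-dione F2. Heating F2 with aniline 10 and catalytic TsOH in toluene should exchange ethanol for the aniline by addition-elimination, as in the amine exchange of beta-alkoxy enones, and give enamine 11. DABCO and Pd(OAc)2 are then added as in the second stage of step 5 to reach 13.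

3. Step 2. The coupling may run on to the second C-Br bond, and imidazole N3 may be quaternised by the bromomaleimide through addition-elimination. The fallback builds the maleimide with the imidazole already in place, sets out from 2 and comes back at 8.
   - Amide coupling of 2 with (1-methylimidazol-5-yl)acetic acid (EDC, HOBt, CH2Cl2) should give N-(2,4-dimethoxybenzyl)-2-(1-methylimidazol-5-yl)acetamide F3.
   - Condensation of F3 with dimethyl oxalate and KOt-Bu in THF (Claisen condensation then imide closure) should give 1-(2,4-dimethoxybenzyl)-3-hydroxy-4-(1-methylimidazol-5-yl)pyrrole-2,5-dione F4.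
   - Tf2O and Et3N in CH2Cl2 at −78 °C should convert F4 into 1-(2,4-dimethoxybenzyl)-4-(1-methylimidazol-5-yl)-2,5-dioxopyrrol-3-yl trifluoromethanesulfonate F5.
   - Sonogashira coupling of F5 with 7 under the conditions of step 3 should give 8. No statistical mono-coupling is involved.

**Further compounds**

F1 | step 5 | 6-bromoindol-1-ylmagnesium bromide | Br[Mg]n1ccc2ccc(Br)cc21
F2 | step 4 | 1-(2,4-dimethoxybenzyl)-3-[(Z)-2-ethoxyvinyl]-4-(1-methylimidazol-5-yl)pyrrole-2,5-dione | Cn1cncc1C1=C(/C=C\OCC)C(=O)N(Cc2ccc(OC)cc2OC)C1=O
F3 | step 2 | N-(2,4-dimethoxybenzyl)-2-(1-methylimidazol-5-yl)acetamide | Cn1cncc1CC(=O)NCc1ccc(OC)cc1OC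
F4 | step 2 | 1-(2,4-dimethoxybenzyl)-3-hydroxy-4-(1-methylimidazol-5-yl)pyrrole-2,5-dione | Cn1cncc1C1=C(O)C(=O)N(Cc2ccc(OC)cc2OC)C1=O
F5 | step 2 | 1-(2,4-dimethoxybenzyl)-4-(1-methylimidazol-5-yl)-2,5-dioxopyrrol-3-yl trifluoromethanesulfonate | Cn1cncc1C1=C(OS(=O)(=O)C(F)(F)F)C(=O)N(Cc2ccc(OC)cc2OC)C1=O
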